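The readings were generated by integration with made-up constants; the scatter is artificial.

Slowness marks the reagent in the beta, epsilon and alpha runs, and the fraction of it left says more than the target made.

| flask | solid substrate | reagent | remark | time |
|---|---|---|---|---|
| beta | 0.15 M | 0.30 M | run made earlier |  |
| epsilon | 0.22 M | 0.30 M | run made earlier |  |
| alpha | 0.30 M | 0.15 M | run made earlier |  |
| flask | 0.30 M | 0.300 M |  | 50 min |

| run | time / min | target / % | solid product / % |
|---|---|---|---|
| beta | 3.00 | 3.8 | 0 |
| beta | 8.00 | 9.8 | 2.9 |
| beta | 15.0 | 20.8 | 13.3 |
| beta | 40.0 | 56.3 | 50.0 |
| epsilon | 5.00 | 2.1 | 1.5 |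
| epsilon | 15.0 | 13.1 | 8.3 |
| epsilon | 25.0 | 24.8 | 20.4 |
| epsilon | 40.0 | 39.3 | 34.2 |
| alpha | 3.00 | 1.0 | 0 |
| alpha | 8.00 | 5.5 | 0 |
| alpha | 15.0 | 5.9 | 4.0 |
| alpha | 40.0 | 14.5 | 14.8 |

(each reading ± 1 percentage point)

- target is meant together with its solid product
- solid, in amounts per volume of the solution: solid substrate, solid product
- at the start none of the solid substrate is in solution
- dissolved substrate means what is dissolved; the solid is not counted in it

Counting one reagent used per target, with the solid product inside the target column, [reagent] at 40.0 min stands at 71.8%, 71.2% and 71.0% of its charge, although the solid substrate goes from 0.15 M in beta to 0.30 M in alpha and the reagent from 0.30 M to 0.15 M. Like fractions at one time do not prove a first-order loss, so this reckoning only assumes that [reagent] goes on falling exponentially at the pace read there, and on that assumption it works with two times: the reagent lifetime, in which [reagent] falls by a factor e at this pace, 118 min, and the 50 min of the flask.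

- how much target and solid product together there is at 50 min, in percent of the solid substrate charged
- concentration of dissolved substrate in solution at 50 min, in percent of saturation

On that assumption their ratio of 0.422 gives 65.6% of the reagent left in the flask, and since its charges are equal (0.30 M and 0.300 M), this reckoning gives 34.4% for target with solid product. The readings hold no column of dissolved substrate, so they give this reckoning no figure for its saturation.

The forecast gives 35%, a little more than this reckoning, and 93% of saturation, holding that “dissolution is much faster than reaction”; the flask gives 34.7% and 6.84%, with 65% of its reagent left.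

    solid product ⇌ target, rate k1*(cs1 - [target]) while solid is left; crystals form when [target] > cs1 (solubility = 3.90 mM, k = 0.00464 s⁻¹)
    2 dissolved substrate → side product A (k = 0.0494 M⁻¹ s⁻¹)
    solid substrate + target → side product B (k = 3.47 × 10⁻⁴ M⁻¹ s⁻¹)
    dissolved substrate + reagent ⇌ target (K = 6.00 M⁻¹, k = 0.0334 M⁻¹ s⁻¹)
    solid substrate ⇌ dissolved substrate, rate k5*(cs5 - [dissolved substrate]) while solid is left; crystals form when [dissolved substrate] > cs5 (solubility = 0.210 M, k = 2.75 × 10⁻⁴ s⁻¹)

The flask with 0.51 M of solid substrate, at the same reagent and time, is reckoned by the same lifetime at 65.5% of reagent left and 20.3% of target with solid product, and it holds 64.4% and 20.1%. In the asked flask at 50.0 min, dissolved substrate has a half-life of 1.8 min by the forward step into target alone, short against the 50 min of the run. At that time dissolved substrate amounts to 4.79% of the charge, while solid substrate still stands at 44.7%.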